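**Strategy.** The quinone C6–C1′ bond is disconnected as a radical conjugate addition. The whole side chain, C1′ to C13′ with its (R)-acetoxy carbon C2′, is C2–C14 of commercial (R)-3-hydroxytetradecanoic acid; its carboxyl carbon is expelled as CO2 to give the C1′ radical. The acceptor is a quinone monoketal, 3,4,4-trimethoxycyclohexa-2,5-dienone, in which the future C1 carbonyl is masked: its only free enone β-carbon is the future C6, so the 2-methoxy-6-alkyl pattern is fixed by the substrate. One operation joins ring and chain with the stereocentre untouched and, after loss of methanol, leaves a p-methoxyphenol one oxidation below the quinone. Precursor: the N-acyloxyphthalimide of the acetoxy acid plus the ketal.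

Key step: step 4

Remark: the stereocentre of the target is read as R (OAc > CH2–quinone > undecyl > H). This is the configuration of (R)-3-hydroxytetradecanoic acid, which is assumed to be purchased enantiopure.

**Step 1**
Reactants: 1 3,4-dimethoxyphenol
Product: 2 3,4,4-trimethoxycyclohexa-2,5-dien-1-one
Conditions: PhI(OAc)2 (1.1 equiv), MeOH, 0 °C to rt
Reagents that add atoms: methanol (CO)
Why: Hypervalent-iodine oxidative dearomatisation of a p-methoxyphenol, in which methanol attacks the para carbon whose methoxy group stabilises the developing cation, so the mixed quinone monoketal should form at C4 only.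

**Step 2**
Reactants: 3 (R)-3-hydroxytetradecanoic acid
Product: 5 (R)-3-acetoxytetradecanoic acid, via mixed anhydride 4 (not isolated)
Conditions: Ac2O (3 equiv), pyridine, CH2Cl2, 0 °C to rt; then H2O, THF, rt
Reagents that add atoms: acetic anhydride (CC(=O)OC(C)=O)
Why: O-Acetylation of a secondary alcohol, in which the carboxyl group is also acetylated to the mixed anhydride that water then cleaves at the unhindered acetyl carbonyl; the C3–O bond is never broken, so the R configuration is kept.

**Step 3**
Reactants: 5 (R)-3-acetoxytetradecanoic acid
Product: 6 1,3-dioxoisoindolin-2-yl (R)-3-acetoxytetradecanoate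
Conditions: N-hydroxyphthalimide (1.1 equiv), DIC (1.1 equiv), DMAP (5 mol%), CH2Cl2, 0 °C to rt
Reagents that add atoms: N-hydroxyphthalimide (O=C1c2ccccc2C(=O)N1O)
Why: Carbodiimide (Steglich-type) esterification to the redox-active ester, where low temperature and only catalytic DMAP should suppress E1cB loss of acetic acid; the stereocentre is not involved.

**Step 4**
Reactants: 6 1,3-dioxoisoindolin-2-yl (R)-3-acetoxytetradecanoate; 2 3,4,4-trimethoxycyclohexa-2,5-dien-1-one (2 equiv)
Product: 8 (R)-1-(5-hydroxy-2,3-dimethoxyphenyl)tridecan-2-yl acetate, via Giese adduct 7 (not isolated)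
Conditions: Ru(bpy)3(PF6)2 (1 mol%), Hantzsch ester (diethyl 2,6-dimethyl-1,4-dihydropyridine-3,5-dicarboxylate, 1.5 equiv), degassed CH2Cl2, blue LEDs, rt; then CSA (0.3 equiv), rt, same pot
Reagents that add atoms: none
Why: Photoexcited Ru(bpy)3 2+ is reductively quenched by the Hantzsch ester and the resulting Ru(I) transfers an electron to 6, which loses phthalimide anion and CO2 to give the primary 2-acetoxytridecyl radical; this adds to C5 of 2, the α-keto radical is reduced and protonated to 7, and mild acid then expels methanol (ketal ionisation, loss of H5, enolisation) to give phenol 8. The closest known reaction type is the photoredox decarboxylative Giese addition of redox-active esters to cyclic enones, followed by the usual acid aromatisation of conjugate adducts of quinone monoketals. No ring is closed. The one new stereocentre, ring C5 of 7, is uncontrolled and is erased on aromatisation, while the acetoxy carbon is β to the radical centre, takes part in no bond change and should keep its R configuration. The step needs regioselectivity and the substrate secures it: C4 is masked as the ketal and C3 is a substituted, methoxy-deactivated β-carbon, so C5 (the future quinone C6) is the only electrophilic enone terminus, and the product enone is a vinylogous ester that should accept no second radical. Addition to the enone at 0.2–0.5 M should outrun both the slow 1,2-acetoxy shift of the β-acetoxyalkyl radical and hydrogen transfer from the Hantzsch ester, and the weak acid should leave excess 2 untouched because its ionisation would give a destabilised phenoxenium-type cation.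

**Step 5**
Reactants: 8 (R)-1-(5-hydroxy-2,3-dimethoxyphenyl)tridecan-2-yl acetate
Product: 9 (R)-1-(5-methoxy-3,6-dioxocyclohexa-1,4-dien-1-yl)tridecan-2-yl acetate
Conditions: PhI(OAc)2 (1.2 equiv), MeCN/H2O (3:1), 0 °C
Reagents that add atoms: water (O)
Why: Hypervalent-iodine oxidative demethylation of a p-methoxyphenol, in which water attacks the methoxy-bearing para carbon and the hemiketal loses methanol to give the p-quinone; the brief, near-neutral conditions should spare the secondary acetate and the stereocentre.

**Compound list**
1 | 3,4-dimethoxyphenol | COc1ccc(O)cc1OC | starting material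
2 | 3,4,4-trimethoxycyclohexa-2,5-dien-1-one | COC1=CC(=O)C=CC1(OC)OC | intermediate
3 | (R)-3-hydroxytetradecanoic acid | CCCCCCCCCCC[C@H](CC(=O)O)O | starting material
4 | acetic (R)-3-acetoxytetradecanoic anhydride (not isolated) | CCCCCCCCCCC[C@H](CC(=O)OC(C)=O)OC(C)=O | intermediate
5 | (R)-3-acetoxytetradecanoic acid | CCCCCCCCCCC[C@H](CC(=O)O)OC(C)=O | intermediate
6 | 1,3-dioxoisoindolin-2-yl (R)-3-acetoxytetradecanoate | CCCCCCCCCCC[C@H](CC(=O)ON1C(=O)c2ccccc2C1=O)OC(C)=O | intermediate
7 | (2R)-1-(2,2,3-trimethoxy-5-oxocyclohex-3-en-1-yl)tridecan-2-yl acetate, both epimers at the ring carbon (not isolated) | CCCCCCCCCCC[C@H](CC1CC(=O)C=C(OC)C1(OC)OC)OC(C)=O | intermediate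
8 | (R)-1-(5-hydroxy-2,3-dimethoxyphenyl)tridecan-2-yl acetate | CCCCCCCCCCC[C@H](Cc1cc(O)cc(OC)c1OC)OC(C)=O | intermediate
9 | (R)-1-(5-methoxy-3,6-dioxocyclohexa-1,4-dien-1-yl)tridecan-2-yl acetate | CCCCCCCCCCC[C@H](CC1=CC(=O)C=C(OC)C1=O)OC(C)=O | target

**Step count and risks**
Total steps: 5. Longest linear sequence: 4 steps (3 → 5 → 6 → 8 → 9); the ketal branch 1 → 2 is one step.

Steps most likely to fail:

1. Step 4. The primary radical may be quenched by hydrogen transfer from the Hantzsch ester before it adds to the β-carbon next to the quaternary ketal carbon, or the dienone ketal may itself be reduced. The fallback sets out from 6 and makes the ring–chain bond by nickel-catalysed decarboxylative Negishi arylation, with no hydrogen donor and no ketal. 1-Methoxy-2-(methoxymethoxy)benzene F1 is lithiated ortho to the MOM ether (n-BuLi, TMEDA, THF, 0 °C) to [3-methoxy-2-(methoxymethoxy)phenyl]lithium F2, which ZnCl2 converts into chlorido[3-methoxy-2-(methoxymethoxy)phenyl]zinc F3. Coupling of F3 with 6 (NiCl2·glyme, 4,4′-di-tert-butyl-2,2′-bipyridine, THF/DMF, rt) should give (R)-1-[3-methoxy-2-(methoxymethoxy)phenyl]tridecan-2-yl acetate F4. Removal of the MOM group (CF3CO2H, CH2Cl2, 0 °C) should give (R)-1-(2-hydroxy-3-methoxyphenyl)tridecan-2-yl acetate F5. Teuber oxidation with Fremy's salt (KH2PO4 buffer, acetone/H2O) at the free para position comes back to the route at 9.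

2. Step 3. Base-promoted loss of acetic acid from the activated ester may occur during esterification or chromatography, giving the 2-enoate. The fallback sets out from 5 and generates the same radical by oxidative rather than reductive fragmentation, with no activated ester: the free acid is decarboxylated photocatalytically in the presence of 2 (4CzIPN with Cs2CO3 in DMF, or an acridine photocatalyst acting by proton-coupled electron transfer, visible light), followed by the same acid treatment. It comes back to the route at 8 via 7 and makes no new compound (entry F0).

3. Step 5. Water may attack at an ortho position, the ring may be over-oxidised, or the electrophilic methoxyquinone may degrade while oxidant is still present. The fallback sets out from 8 and separates oxidation from release of the quinone: PhI(OAc)2 in anhydrous MeOH (0 °C) should give the monoketal (R)-1-(5,6,6-trimethoxy-3-oxocyclohexa-1,4-dien-1-yl)tridecan-2-yl acetate F6, which is isolated and then hydrolysed without oxidant (aqueous oxalic acid, THF, rt) to come back at 9.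

**Further compounds**
F1 | step 4 | 1-methoxy-2-(methoxymethoxy)benzene | COCOc1ccccc1OC
F2 | step 4 | [3-methoxy-2-(methoxymethoxy)phenyl]lithium | [Li]c1cccc(OC)c1OCOC
F3 | step 4 | chlorido[3-methoxy-2-(methoxymethoxy)phenyl]zinc | Cl[Zn]c1cccc(OC)c1OCOC
F4 | step 4 | (R)-1-[3-methoxy-2-(methoxymethoxy)phenyl]tridecan-2-yl acetate | CCCCCCCCCCC[C@H](Cc1cccc(OC)c1OCOC)OC(C)=O
F5 | step 4 | (R)-1-(2-hydroxy-3-methoxyphenyl)tridecan-2-yl acetate | CCCCCCCCCCC[C@H](Cc1cccc(OC)c1O)OC(C)=O
F0 | step 3 | none | none
F6 | step 5 | (R)-1-(5,6,6-trimethoxy-3-oxocyclohexa-1,4-dien-1-yl)tridecan-2-yl acetate | CCCCCCCCCCC[C@H](CC1=CC(=O)C=C(OC)C1(OC)OC)OC(C)=O
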